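**Retrosynthetic overview**
1. Target ⇒ global desilylation and two ester C–O bonds: diol 16 + 2 × 4-(TBSO)benzoic acid 21 (from 4-bromophenol and CO2).
2. 16 ⇒ C5–vinyl Suzuki coupling: aryl bromide 14 + (E)-alkenyl boronate 3 (from propargyl alcohol; used twice).
3. 14 ⇒ Pd-catalysed enantioselective [3+2] oxyarylation forming C3–C3a and C2–O in one step: iodophenol 13 + (E)-sinapyl bis-silyl ether 9.
4. 9 ⇒ Suzuki coupling of aryl bromide 8 (phenol → dibromide → syringol → bromide → TIPS ether) with 3; 13 ⇒ catechol via guaiacol, bromination, iodination.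
5. Ring order: both benzene rings are bought as such; the only ring built is the dihydrofuran, closed in step 11 with both stereocentres.

Assumption: catalytic-cycle metal species, transient activated acyl species and the partly converted species of steps that run one transformation two or three times in one pot (3, 4, 13, 16, 17) are not numbered; the enantiomer of t-Bu-PHOX in step 11 is chosen so that 14 is formed as drawn, with the sense of induction checked after the first run.

**Step 1**
Reactants: 1 prop-2-yn-1-ol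
Product: 2 tert-butyldimethyl(prop-2-yn-1-yloxy)silane
Conditions: TBSCl, imidazole, CH2Cl2, 0 °C → rt
Reagents that add atoms: tert-butyldimethylsilyl chloride, CC(C)(C)[Si](C)(C)Cl
Why: Standard silylation of a primary alcohol (Corey silyl ether formation).

**Step 2**
Reactants: 2 tert-butyldimethyl(prop-2-yn-1-yloxy)silane
Product: 3 (E)-tert-butyldimethyl{[3-(4,4,5,5-tetramethyl-1,3,2-dioxaborolan-2-yl)prop-2-en-1-yl]oxy}silane
Conditions: HBpin (1.1 equiv), Cp2Zr(H)Cl (5 mol %), Et3N (10 mol %), neat, 60 °C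
Reagents that add atoms: pinacolborane, CC1(C)OBOC1(C)C
Why: Zirconocene-hydride-catalysed hydroboration of a terminal alkyne is a syn, anti-Markovnikov addition and gives only the (E)-alkenyl boronate.

**Step 3**
Reactants: 4 phenol
Product: 5 2,6-dibromophenol
Conditions: NBS (2.0 equiv), i-Pr2NH (0.2 equiv), CH2Cl2, rt
Reagents that add atoms: N-bromosuccinimide, O=C1CCC(=O)N1Br
Why: Amine-mediated electrophilic aromatic bromination delivers bromine through a hydrogen-bonded N-bromoamine to both ortho positions and leaves the para position free.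

**Step 4**
Reactants: 5 2,6-dibromophenol
Product: 6 2,6-dimethoxyphenol
Conditions: NaOMe (6 equiv, 25 % in MeOH), CuI (20 mol %), DMF, 110 °C; then aq. HCl
Reagents that add atoms: sodium methoxide, C[O-].[Na+]
Why: Ullmann-type copper-catalysed methoxylation of aryl bromides, the same reaction used to make syringyl compounds from dibromophenols.

**Step 5**
Reactants: 6 2,6-dimethoxyphenol
Product: 7 4-bromo-2,6-dimethoxyphenol
Conditions: NBS (1.0 equiv), CHCl3, −45 °C → rt
Reagents that add atoms: N-bromosuccinimide, O=C1CCC(=O)N1Br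
Why: Electrophilic aromatic bromination goes para to the free phenol OH, the strongest director, at low temperature.

**Step 6**
Reactants: 7 4-bromo-2,6-dimethoxyphenol
Product: 8 (4-bromo-2,6-dimethoxyphenoxy)triisopropylsilane
Conditions: TIPSCl, imidazole, DMF, 40 °C
Reagents that add atoms: triisopropylsilyl chloride, CC(C)[Si](Cl)(C(C)C)C(C)C
Why: Silyl ether formation; the TIPS aryl ether is chosen because it survives the basic couplings and the acidic step 13.

**Step 7**
Reactants: 8 (4-bromo-2,6-dimethoxyphenoxy)triisopropylsilane; 3 (E)-alkenyl boronate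
Product: 9 tert-butyl{[(E)-3-(3,5-dimethoxy-4-triisopropylsilyloxyphenyl)prop-2-en-1-yl]oxy}dimethylsilane (sinapyl alcohol bis-silyl ether)
Conditions: Pd(OAc)2 (3 mol %), SPhos (6 mol %), K3PO4, THF/H2O 10:1, 60 °C
Reagents that add atoms: none
Why: Suzuki–Miyaura coupling of an unhindered electron-rich aryl bromide with an alkenyl boronate retains the E geometry.

**Step 8**
Reactants: 10 catechol
Product: 11 2-methoxyphenol (guaiacol)
Conditions: MeI (0.9 equiv), K2CO3 (1.0 equiv), acetone, 56 °C (catechol in excess, recovered)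
Reagents that add atoms: iodomethane, CI
Why: Williamson mono-O-methylation; sub-stoichiometric MeI keeps dimethylation low.

**Step 9**
Reactants: 11 2-methoxyphenol
Product: 12 4-bromo-2-methoxyphenol
Conditions: NBS (1.0 equiv), MeCN, 0 °C → rt
Reagents that add atoms: N-bromosuccinimide, O=C1CCC(=O)N1Br
Why: Electrophilic aromatic bromination para to the phenol OH, which out-directs the OMe group.

**Step 10**
Reactants: 12 4-bromo-2-methoxyphenol
Product: 13 4-bromo-2-iodo-6-methoxyphenol
Conditions: I2 (1.05 equiv), NaHCO3, H2O/MeOH, rt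
Reagents that add atoms: iodine, II
Why: Electrophilic aromatic iodination of the phenoxide goes to the only free ortho position, as in the preparation of 5-iodovanillin.

**Step 11**
Reactants: 13 4-bromo-2-iodo-6-methoxyphenol; 9 sinapyl alcohol bis-silyl ether (1.2 equiv)
Product: 14 tert-butyl{[(2S,3R)-5-bromo-2-(3,5-dimethoxy-4-triisopropylsilyloxyphenyl)-7-methoxy-2,3-dihydro-1-benzofuran-3-yl]methoxy}dimethylsilane (trans)
Conditions: Pd2(dba)3·CHCl3 (2.5 mol %), t-Bu-PHOX (6 mol %, whichever enantiomer leads to the 2S,3R product), Ag2CO3 (0.6 equiv), acetone, 45 °C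
Reagents that add atoms: none
Why: Proposed new method: an enantioselective intermolecular Pd-catalysed syn-oxyarylation ([3+2] heteroannulation) of an acyclic (E)-cinnamyl ether, in which Pd(0)/t-Bu-PHOX inserts into the C–I bond of 13 (C–Br untouched at 45 °C), Ag+ removes iodide, the cationic aryl-Pd adds syn and face-selectively to 9 with the aryl group going to the CH2OTBS-bearing carbon (this sets C3 = R and leaves Pd benzylic as an η3-benzyl species stabilised by the electron-rich ring), the neighbouring phenoxide then binds Pd to give a six-membered oxapalladacycle whose filled coordination sphere blocks β-hydride elimination, and C(sp3)–O reductive elimination with retention gives net syn addition across the E-alkene and therefore the trans (2S,3R) ring (any ionisation of the benzylic C–Pd bond also collapses to the more stable trans isomer); the closest known reaction types are the Larock heteroannulation of o-halophenols with 1,3-dienes (π-allyl in place of π-benzyl, also known in asymmetric form) and the racemic Pd/Ag2CO3 oxyarylation of cyclic styrenes such as 2H-chromenes.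

**Step 12**
Reactants: 14 bromo-dihydrobenzofuran; 3 (E)-alkenyl boronate (1.3 equiv)
Product: 15 tert-butyl{[(E)-3-[(2S,3R)-3-(tert-butyldimethylsilyloxymethyl)-2-(3,5-dimethoxy-4-triisopropylsilyloxyphenyl)-7-methoxy-2,3-dihydro-1-benzofuran-5-yl]prop-2-en-1-yl]oxy}dimethylsilane
Conditions: Pd(OAc)2 (3 mol %), SPhos (6 mol %), K3PO4, THF/H2O 10:1, 60 °C
Reagents that add atoms: none
Why: Suzuki–Miyaura coupling at the remaining aryl bromide installs the (E)-propenyl chain; neither stereocentre is acidic, and silyl ethers are inert to Pd(0).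

**Step 13**
Reactants: 15 tris-silyl ether
Product: 16 [(2S,3R)-2-(3,5-dimethoxy-4-triisopropylsilyloxyphenyl)-5-[(E)-3-hydroxyprop-1-en-1-yl]-7-methoxy-2,3-dihydro-1-benzofuran-3-yl]methanol
Conditions: CSA (0.2 equiv), MeOH/CH2Cl2 1:1, 0 °C
Reagents that add atoms: none
Why: Acid-catalysed methanolysis cleaves primary alkyl TBS ethers much faster than an aryl TIPS ether, and low temperature protects the cinnamyl alcohol.

**Step 14**
Reactants: 17 4-bromophenol
Product: 18 (4-bromophenoxy)(tert-butyl)dimethylsilane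
Conditions: TBSCl, imidazole, DMF, rt
Reagents that add atoms: tert-butyldimethylsilyl chloride, CC(C)(C)[Si](C)(C)Cl
Why: Standard phenol silylation.

**Step 15**
Reactants: 18 (4-bromophenoxy)(tert-butyl)dimethylsilane
Product: 21 4-(tert-butyldimethylsilyloxy)benzoic acid, via aryllithium 19 (not isolated), via lithium carboxylate 20 (not isolated)
Conditions: n-BuLi (1.05 equiv), THF, −78 °C; CO2; cold 1 M HCl to pH 3
Reagents that add atoms: carbon dioxide, O=C=O; n-butyllithium, [Li]CCCC (its lithium stays only in 19 and 20)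
Why: Bromine–lithium exchange followed by carboxylation; the para silyl ether cannot migrate and survives at −78 °C.

**Step 16**
Reactants: 16 diol; 21 4-(tert-butyldimethylsilyloxy)benzoic acid (2.4 equiv)
Product: 22 (E)-3-[(2S,3R)-3-{[4-(tert-butyldimethylsilyloxy)benzoyl]oxymethyl}-2-(3,5-dimethoxy-4-triisopropylsilyloxyphenyl)-7-methoxy-2,3-dihydro-1-benzofuran-5-yl]prop-2-en-1-yl 4-(tert-butyldimethylsilyloxy)benzoate
Conditions: DIC (2.6 equiv), DMAP (0.3 equiv), CH2Cl2, 0 °C → rt
Reagents that add atoms: none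
Why: Steglich esterification acylates both primary alcohols under neutral conditions that do not ionise the cinnamyl position, and the only phenol present is silyl-protected.

**Step 17**
Reactants: 22 tris-silylated bis-ester
Product: 23 quiquesetinerviusin B
Conditions: TBAF (4 equiv), AcOH (4 equiv), THF, 0 °C → rt
Reagents that add atoms: none
Why: Buffered fluoride desilylation removes all three aryl silyl ethers without touching the two benzoate esters or the trans-dihydrobenzofuran stereocentres.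

**Compound list**
1 | prop-2-yn-1-ol | C#CCO | starting material
2 | tert-butyldimethyl(prop-2-yn-1-yloxy)silane | C#CCO[Si](C)(C)C(C)(C)C | intermediate
3 | (E)-tert-butyldimethyl{[3-(4,4,5,5-tetramethyl-1,3,2-dioxaborolan-2-yl)prop-2-en-1-yl]oxy}silane | CC(C)(C)[Si](C)(C)OC/C=C/B1OC(C)(C)C(C)(C)O1 | intermediate
4 | phenol | Oc1ccccc1 | starting material
5 | 2,6-dibromophenol | Oc1c(Br)cccc1Br | intermediate
6 | 2,6-dimethoxyphenol | COc1cccc(OC)c1O | intermediate
7 | 4-bromo-2,6-dimethoxyphenol | COc1cc(Br)cc(OC)c1O | intermediate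
8 | (4-bromo-2,6-dimethoxyphenoxy)triisopropylsilane | COc1cc(Br)cc(OC)c1O[Si](C(C)C)(C(C)C)C(C)C | intermediate
9 | tert-butyl{[(E)-3-(3,5-dimethoxy-4-triisopropylsilyloxyphenyl)prop-2-en-1-yl]oxy}dimethylsilane | COc1cc(/C=C/CO[Si](C)(C)C(C)(C)C)cc(OC)c1O[Si](C(C)C)(C(C)C)C(C)C | intermediate
10 | catechol | Oc1ccccc1O | starting material
11 | 2-methoxyphenol | COc1ccccc1O | intermediate
12 | 4-bromo-2-methoxyphenol | COc1cc(Br)ccc1O | intermediate
13 | 4-bromo-2-iodo-6-methoxyphenol | COc1cc(Br)cc(I)c1O | intermediate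
14 | tert-butyl{[(2S,3R)-5-bromo-2-(3,5-dimethoxy-4-triisopropylsilyloxyphenyl)-7-methoxy-2,3-dihydro-1-benzofuran-3-yl]methoxy}dimethylsilane | COc1cc([C@H]2Oc3c(OC)cc(Br)cc3[C@@H]2CO[Si](C)(C)C(C)(C)C)cc(OC)c1O[Si](C(C)C)(C(C)C)C(C)C | intermediate
15 | tert-butyl{[(E)-3-[(2S,3R)-3-(tert-butyldimethylsilyloxymethyl)-2-(3,5-dimethoxy-4-triisopropylsilyloxyphenyl)-7-methoxy-2,3-dihydro-1-benzofuran-5-yl]prop-2-en-1-yl]oxy}dimethylsilane | COc1cc([C@H]2Oc3c(OC)cc(/C=C/CO[Si](C)(C)C(C)(C)C)cc3[C@@H]2CO[Si](C)(C)C(C)(C)C)cc(OC)c1O[Si](C(C)C)(C(C)C)C(C)C | intermediate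
16 | [(2S,3R)-2-(3,5-dimethoxy-4-triisopropylsilyloxyphenyl)-5-[(E)-3-hydroxyprop-1-en-1-yl]-7-methoxy-2,3-dihydro-1-benzofuran-3-yl]methanol | COc1cc([C@H]2Oc3c(OC)cc(/C=C/CO)cc3[C@@H]2CO)cc(OC)c1O[Si](C(C)C)(C(C)C)C(C)C | intermediate
17 | 4-bromophenol | Oc1ccc(Br)cc1 | starting material
18 | (4-bromophenoxy)(tert-butyl)dimethylsilane | CC(C)(C)[Si](C)(C)Oc1ccc(Br)cc1 | intermediate
19 | [4-(tert-butyldimethylsilyloxy)phenyl]lithium | [Li]c1ccc(O[Si](C)(C)C(C)(C)C)cc1 | intermediate (not isolated)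
20 | lithium 4-(tert-butyldimethylsilyloxy)benzoate | [Li+].[O-]C(=O)c1ccc(O[Si](C)(C)C(C)(C)C)cc1 | intermediate (not isolated)
21 | 4-(tert-butyldimethylsilyloxy)benzoic acid | CC(C)(C)[Si](C)(C)Oc1ccc(C(=O)O)cc1 | intermediate
22 | (E)-3-[(2S,3R)-3-{[4-(tert-butyldimethylsilyloxy)benzoyl]oxymethyl}-2-(3,5-dimethoxy-4-triisopropylsilyloxyphenyl)-7-methoxy-2,3-dihydro-1-benzofuran-5-yl]prop-2-en-1-yl 4-(tert-butyldimethylsilyloxy)benzoate | COc1cc([C@H]2Oc3c(OC)cc(/C=C/COC(=O)c4ccc(O[Si](C)(C)C(C)(C)C)cc4)cc3[C@@H]2COC(=O)c2ccc(O[Si](C)(C)C(C)(C)C)cc2)cc(OC)c1O[Si](C(C)C)(C(C)C)C(C)C | intermediate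
23 | quiquesetinerviusin B | COc1cc([C@H]2Oc3c(OC)cc(/C=C/COC(=O)c4ccc(O)cc4)cc3[C@@H]2COC(=O)c2ccc(O)cc2)cc(OC)c1O | target

**Totals**
Total step count: 17.
Longest linear sequence: 10 steps (3, 4, 5, 6, 7, 11, 12, 13, 16, 17; from phenol 4).

**Three steps most likely to fail**

Step 11 (proposed new oxyarylation): β-hydride elimination to the plain Heck product and low ee are both possible. The fallback uses known rhodium carbenoid C–H insertion chemistry; it sets out from 8 and 13 and comes back at 14. Bromine–lithium exchange on 8 (n-BuLi, THF, −78 °C) and a DMF quench give 3,5-dimethoxy-4-(triisopropylsilyloxy)benzaldehyde F1. NaBH4 in MeOH reduces it to [3,5-dimethoxy-4-(triisopropylsilyloxy)phenyl]methanol F2. Mitsunobu etherification of F2 with iodophenol 13 (PPh3, DIAD, THF) gives 5-bromo-1-iodo-3-methoxy-2-{[3,5-dimethoxy-4-(triisopropylsilyloxy)benzyl]oxy}benzene F3. Pd-catalysed coupling of the aryl iodide with ethyl diazoacetate (Pd(PPh3)4, Ag2CO3, Et3N, toluene, rt) gives ethyl 2-(5-bromo-3-methoxy-2-{[3,5-dimethoxy-4-(triisopropylsilyloxy)benzyl]oxy}phenyl)-2-diazoacetate F4. Intramolecular benzylic C–H insertion with Rh2(R-PTTL)4 (1 mol %, toluene, −60 °C) gives the cis ester ethyl (2S,3R)-5-bromo-2-(3,5-dimethoxy-4-triisopropylsilyloxyphenyl)-7-methoxy-2,3-dihydro-1-benzofuran-3-carboxylate F5; the mirror-image catalyst is used if the first run gives the 2R series. Epimerisation at C3 with DBU (toluene, 60 °C) gives the trans ester ethyl (2S,3S)-5-bromo-2-(3,5-dimethoxy-4-triisopropylsilyloxyphenyl)-7-methoxy-2,3-dihydro-1-benzofuran-3-carboxylate F6. DIBAL-H (CH2Cl2, −78 → 0 °C) gives [(2S,3R)-5-bromo-2-(3,5-dimethoxy-4-triisopropylsilyloxyphenyl)-7-methoxy-2,3-dihydro-1-benzofuran-3-yl]methanol F7, and TBSCl/imidazole converts it to 14.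

Step 4 (double Ullmann methoxylation of a free dibromophenol): hydrodebromination or a stalled mono-methoxy product are the risks. The fallback replaces copper substitution by directed ortho-metalation and oxidation; it sets out from 11 and comes back at 6, so steps 3 and 4 are bypassed. Guaiacol 11 is protected (MOMCl, i-Pr2NEt, CH2Cl2) as 1-methoxy-2-(methoxymethoxy)benzene F8. Lithiation ortho to the OMOM group (n-BuLi, TMEDA, THF, 0 °C), B(OMe)3 and H2O2/NaOH give 3-methoxy-2-(methoxymethoxy)phenol F9. MeI/K2CO3 in acetone gives 1,3-dimethoxy-2-(methoxymethoxy)benzene F10, and HCl in MeOH (50 °C) removes the MOM group to give 6.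

Step 13 (selective removal of two alkyl TBS ethers beside an aryl TIPS ether on an acid-sensitive cinnamyl system): the risks are allylic methanolysis or partial loss of TIPS. The fallback drops the selective deprotection and relies on chemoselective esterification instead; it sets out from 15 and comes back at 23. TBAF (4 equiv, THF, 0 °C → rt) removes all three silyl groups to give 4-[(2S,3R)-3-(hydroxymethyl)-5-[(E)-3-hydroxyprop-1-en-1-yl]-7-methoxy-2,3-dihydro-1-benzofuran-2-yl]-2,6-dimethoxyphenol F11. Mitsunobu esterification with acid 21 (2.2 equiv, PPh3, DIAD, THF, 0 °C) acylates only the two primary alcohols, because the carboxylic acid far out-competes the hindered phenol as pronucleophile, and gives (E)-3-[(2S,3R)-3-{[4-(tert-butyldimethylsilyloxy)benzoyl]oxymethyl}-2-(4-hydroxy-3,5-dimethoxyphenyl)-7-methoxy-2,3-dihydro-1-benzofuran-5-yl]prop-2-en-1-yl 4-(tert-butyldimethylsilyloxy)benzoate F12. TBAF/AcOH (THF, 0 °C) then removes the two aryl TBS groups to give 23.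

**Further compounds**
F1 | step 11 | 3,5-dimethoxy-4-(triisopropylsilyloxy)benzaldehyde | COc1cc(C=O)cc(OC)c1O[Si](C(C)C)(C(C)C)C(C)C
F2 | step 11 | [3,5-dimethoxy-4-(triisopropylsilyloxy)phenyl]methanol | COc1cc(CO)cc(OC)c1O[Si](C(C)C)(C(C)C)C(C)C
F3 | step 11 | 5-bromo-1-iodo-3-methoxy-2-{[3,5-dimethoxy-4-(triisopropylsilyloxy)benzyl]oxy}benzene | COc1cc(Br)cc(I)c1OCc1cc(OC)c(O[Si](C(C)C)(C(C)C)C(C)C)c(OC)c1
F4 | step 11 | ethyl 2-(5-bromo-3-methoxy-2-{[3,5-dimethoxy-4-(triisopropylsilyloxy)benzyl]oxy}phenyl)-2-diazoacetate | CCOC(=O)C(=[N+]=[N-])c1cc(Br)cc(OC)c1OCc1cc(OC)c(O[Si](C(C)C)(C(C)C)C(C)C)c(OC)c1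
F5 | step 11 | ethyl (2S,3R)-5-bromo-2-(3,5-dimethoxy-4-triisopropylsilyloxyphenyl)-7-methoxy-2,3-dihydro-1-benzofuran-3-carboxylate (cis) | COc1cc([C@H]2Oc3c(OC)cc(Br)cc3[C@H]2C(=O)OCC)cc(OC)c1O[Si](C(C)C)(C(C)C)C(C)C
F6 | step 11 | ethyl (2S,3S)-5-bromo-2-(3,5-dimethoxy-4-triisopropylsilyloxyphenyl)-7-methoxy-2,3-dihydro-1-benzofuran-3-carboxylate (trans) | COc1cc([C@H]2Oc3c(OC)cc(Br)cc3[C@@H]2C(=O)OCC)cc(OC)c1O[Si](C(C)C)(C(C)C)C(C)C
F7 | step 11 | [(2S,3R)-5-bromo-2-(3,5-dimethoxy-4-triisopropylsilyloxyphenyl)-7-methoxy-2,3-dihydro-1-benzofuran-3-yl]methanol | COc1cc([C@H]2Oc3c(OC)cc(Br)cc3[C@@H]2CO)cc(OC)c1O[Si](C(C)C)(C(C)C)C(C)C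
F8 | step 4 | 1-methoxy-2-(methoxymethoxy)benzene | COCOc1ccccc1OC
F9 | step 4 | 3-methoxy-2-(methoxymethoxy)phenol | COCOc1c(O)cccc1OC
F10 | step 4 | 1,3-dimethoxy-2-(methoxymethoxy)benzene | COCOc1c(OC)cccc1OC
F11 | step 13 | 4-[(2S,3R)-3-(hydroxymethyl)-5-[(E)-3-hydroxyprop-1-en-1-yl]-7-methoxy-2,3-dihydro-1-benzofuran-2-yl]-2,6-dimethoxyphenol | COc1cc([C@H]2Oc3c(OC)cc(/C=C/CO)cc3[C@@H]2CO)cc(OC)c1O
F12 | step 13 | (E)-3-[(2S,3R)-3-{[4-(tert-butyldimethylsilyloxy)benzoyl]oxymethyl}-2-(4-hydroxy-3,5-dimethoxyphenyl)-7-methoxy-2,3-dihydro-1-benzofuran-5-yl]prop-2-en-1-yl 4-(tert-butyldimethylsilyloxy)benzoate | COc1cc([C@H]2Oc3c(OC)cc(/C=C/COC(=O)c4ccc(O[Si](C)(C)C(C)(C)C)cc4)cc3[C@@H]2COC(=O)c2ccc(O[Si](C)(C)C(C)(C)C)cc2)cc(OC)c1O
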